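**Assumption:** (S)-4-benzyloxazolidin-2-one is used as a recoverable chiral auxiliary and counted as a reagent. It is recovered in Step 11. MOM groups protect both phenols until Step 14.

## Retrosynthetic overview
1. The target is the bis-phenol of the bis-MOM ether **17**. The C4–syringyl bond is made by Ni-catalysed radical cross-coupling of primary iodide **16** with aryl bromide **9**.
2. **16** comes from Evans imide **14**. The erythro (2S,3S-type) 2,3-dimethyl pattern is set by Evans α-methylation. That step follows a benzylic-radical conjugate addition of **5** to N-crotonyl imide **12**, which forms the C1–C2 bond and the β-stereocentre.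
3. Both new stereocentres form on the same face of the chelated imide, anti to the benzyl group of the (S)-auxiliary.
4. No new ring is formed. The guaiacyl unit (**5**) is built from p-cresol and the syringyl unit (**9**) from phenol, each by bromination and Cu-methoxylation.

## Route

**Step 1**
Reactants: **1** p-cresol
Product: **2** 2-bromo-4-methylphenol
Conditions: Br2, CH2Cl2, −10 → 0 °C
Reagents that add atoms: bromine, BrBr
Why: Electrophilic aromatic bromination goes ortho to the strongly activating OH because the para position is blocked.

**Step 2**
Reactants: **2**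
Product: **3** 2-methoxy-4-methylphenol (creosol)
Conditions: NaOMe, CuBr (cat.), DMF/MeOH, 110 °C
Reagents that add atoms: sodium methoxide, C[O-].[Na+]
Why: Ullmann-type Cu-catalysed methoxylation of the aryl bromide, assisted by the ortho phenoxide.

**Step 3**
Reactants: **3**
Product: **4** 1-(methoxymethoxy)-2-methoxy-4-methylbenzene
Conditions: MOMCl, i-Pr2NEt, CH2Cl2, 0 °C → rt
Reagents that add atoms: chloromethyl methyl ether, COCCl
Why: The phenol is protected as a MOM acetal so that it survives the radical, enolate and reductive steps.

**Step 4**
Reactants: **4**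
Product: **5** 4-(bromomethyl)-1-(methoxymethoxy)-2-methoxybenzene
Conditions: NBS, AIBN (cat.), PhCF3, 80 °C; crude product used at once
Reagents that add atoms: N-bromosuccinimide, O=C1CCC(=O)N1Br
Why: Wohl–Ziegler benzylic bromination gives the benzylic radical precursor.

**Step 5**
Reactants: **6** phenol
Product: **7** 2,4,6-tribromophenol
Conditions: Br2 (3.1 equiv), H2O, rt
Reagents that add atoms: bromine, BrBr
Why: Exhaustive electrophilic bromination of the phenol at the ortho and para positions.

**Step 6**
Reactants: **7**
Product: **8** 4-bromo-2,6-dimethoxyphenol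
Conditions: NaOMe (5 equiv), CuI (cat.), MeOH/DMF, 90 °C
Reagents that add atoms: sodium methoxide, C[O-].[Na+]
Why: Cu-catalysed methoxylation replaces the two ortho bromides, which are activated by the adjacent phenoxide, and leaves the para bromide for the later coupling.

**Step 7**
Reactants: **8**
Product: **9** 5-bromo-1,3-dimethoxy-2-(methoxymethoxy)benzene
Conditions: MOMCl, i-Pr2NEt, CH2Cl2, 0 °C → rt
Reagents that add atoms: chloromethyl methyl ether, COCCl
Why: MOM protection of the phenol, so that it is compatible with the Ni/Zn coupling.

**Step 8**
Reactants: **10** (E)-crotonyl chloride; **11** (S)-4-benzyloxazolidin-2-one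
Product: **12** (S)-4-benzyl-3-[(E)-but-2-enoyl]oxazolidin-2-one
Conditions: n-BuLi, THF, −78 °C; then **10**
Reagents that add atoms: none
Why: N-acylation of the lithiated oxazolidinone installs the chiral Michael acceptor.

**Step 9**
Reactants: **12**, **5**
Product: **13** (S)-4-benzyl-3-[(S)-4-(3-methoxy-4-(methoxymethoxy)phenyl)-3-methylbutanoyl]oxazolidin-2-one
Conditions: Bu3SnH (syringe pump), Et3B/air, MgBr2·OEt2, CH2Cl2, −78 °C
Reagents that add atoms: none (the hydrogen comes from Bu3SnH)
Why: This is the radical C1–C2 bond-forming step. Mg2+ chelates the imide and holds the enoyl s-cis. The nucleophilic benzylic radical adds to Cβ anti to the auxiliary benzyl group, which gives the (S)-β-centre. The α-radical is then reduced by Bu3SnH.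
Proposed new method: This extends Lewis-acid-chelated Giese additions of alkyl radicals to N-enoyl oxazolidinones to an electron-rich benzylic radical. The benzylic radical is polarity-matched to the chelated, electron-poor enoyl. Slow Bu3SnH delivery and excess **5** limit simple reduction of **5** to ArCH3 and bibenzyl formation. The closest known reaction is the Sibi/Porter chelate-controlled radical conjugate addition.

**Step 10**
Reactants: **13**
Product: **14** (S)-4-benzyl-3-[(2S,3S)-4-aryl-2,3-dimethylbutanoyl]oxazolidin-2-one, Ar = 3-methoxy-4-(methoxymethoxy)phenyl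
Conditions: NaHMDS, THF, −78 °C; then MeI, −78 → −40 °C
Reagents that add atoms: methyl iodide, CI
Why: Evans alkylation of the chelated Z-enolate. MeI attacks anti to the benzyl group, on the same face used in Step 9. This sets the α-centre and gives the erythro relationship to the β-centre.

**Step 11**
Reactants: **14**
Product: **15** (2S,3S)-4-[3-methoxy-4-(methoxymethoxy)phenyl]-2,3-dimethylbutan-1-ol; auxiliary **11** recovered
Conditions: LiBH4, MeOH (1 equiv), Et2O, 0 °C
Reagents that add atoms: none
Why: Reductive cleavage of the imide to the primary alcohol. The two stereocentres are no longer α to a carbonyl and cannot epimerise.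

**Step 12**
Reactants: **15**
Product: **16** 4-[(2S,3S)-4-iodo-2,3-dimethylbutyl]-2-methoxy-1-(methoxymethoxy)benzene
Conditions: I2, PPh3, imidazole, CH2Cl2, 0 °C → rt
Reagents that add atoms: iodine, II
Why: Appel iodination of the primary alcohol occurs at CH2 and does not touch the stereocentres.

**Step 13**
Reactants: **16**, **9**
Product: **17** bis(MOM) ether of the target, COc1cc(C[C@H](C)[C@H](C)Cc2cc(OC)c(OCOC)c(OC)c2)ccc1OCOC
Conditions: NiBr2·diglyme (10 mol %), 4,4′-di-tert-butyl-2,2′-bipyridine (10 mol %), Zn, DMA, 60 °C
Reagents that add atoms: none (the aryl group comes from **9**)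
Why: Ni-catalysed reductive cross-electrophile coupling, in which a primary alkyl radical from the iodide is captured by an Ar–Ni species. The stereocentres are β and γ to the reacting carbon and are untouched. The descriptors change to (S,R) only because the CIP priorities change.

**Step 14**
Reactants: **17**
Product: **18** target, (S,R)-4,4′-(2,3-dimethylbutane-1,4-diyl) guaiacyl/syringyl bisphenol
Conditions: 3 M HCl, MeOH/THF, 50 °C
Reagents that add atoms: none
Why: Acidic cleavage of the two aryl MOM acetals gives the free phenols. The benzylic alkyl stereocentres are unaffected.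

## Compound list
1 | p-cresol | Cc1ccc(O)cc1 | starting material
2 | 2-bromo-4-methylphenol | Cc1ccc(O)c(Br)c1 | intermediate
3 | 2-methoxy-4-methylphenol | COc1cc(C)ccc1O | intermediate
4 | 1-(methoxymethoxy)-2-methoxy-4-methylbenzene | COCOc1ccc(C)cc1OC | intermediate
5 | 4-(bromomethyl)-1-(methoxymethoxy)-2-methoxybenzene | COCOc1ccc(CBr)cc1OC | intermediate
6 | phenol | Oc1ccccc1 | starting material
7 | 2,4,6-tribromophenol | Oc1c(Br)cc(Br)cc1Br | intermediate
8 | 4-bromo-2,6-dimethoxyphenol | COc1cc(Br)cc(OC)c1O | intermediate
9 | 5-bromo-1,3-dimethoxy-2-(methoxymethoxy)benzene | COCOc1c(OC)cc(Br)cc1OC | intermediate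
10 | (E)-crotonyl chloride | C/C=C/C(Cl)=O | starting material
11 | (S)-4-benzyloxazolidin-2-one | O=C1N[C@@H](Cc2ccccc2)CO1 | starting material (auxiliary, recovered)
12 | N-crotonyl-(S)-4-benzyloxazolidinone | C/C=C/C(=O)N1C(=O)OC[C@@H]1Cc1ccccc1 | intermediate
13 | β-(guaiacylmethyl) imide | O=C(C[C@@H](C)Cc1ccc(OCOC)c(OC)c1)N1C(=O)OC[C@@H]1Cc1ccccc1 | intermediate
14 | α-methyl imide | O=C([C@@H](C)[C@@H](C)Cc1ccc(OCOC)c(OC)c1)N1C(=O)OC[C@@H]1Cc1ccccc1 | intermediate
15 | (2S,3S)-aryl-2,3-dimethylbutan-1-ol | OC[C@@H](C)[C@@H](C)Cc1ccc(OCOC)c(OC)c1 | intermediate
16 | (2S,3S)-primary iodide | IC[C@@H](C)[C@@H](C)Cc1ccc(OCOC)c(OC)c1 | intermediate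
17 | bis-MOM ether of the target | COc1cc(C[C@H](C)[C@H](C)Cc2cc(OC)c(OCOC)c(OC)c2)ccc1OCOC | intermediate
18 | CID53359576 | COc1cc(C[C@H](C)[C@H](C)Cc2cc(OC)c(O)c(OC)c2)ccc1O | target

## Totals
Total steps: 14. Longest linear sequence: 10 steps (p-cresol → 2 → 3 → 4 → 5 → 13 → 14 → 15 → 16 → 17 → 18, i.e. Steps 1–4, then 9–14).

Three steps most likely to fail:
1. **Step 9** (benzylic radical conjugate addition). The benzyl bromide may simply be reduced or dimerise, and the diastereoselectivity may be only moderate.
   Fallback: a polar route. Add the benzylic Grignard from **5**, with CuBr·SMe2, to **12**, which should give the same anti-to-benzyl face selectivity.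
2. **Step 6** (selective ortho-methoxylation while keeping the para bromide).
   Fallback: use the syringyl unit as the benzylic fragment and the guaiacyl unit as the aryl bromide. Prepare syringyl benzyl bromide from p-cresol (2,6-dibromination, CuI/NaOMe, MOM protection, NBS). Use the (R)-auxiliary, so the radical-derived carbon is R and carries syringyl. Couple the iodide to MOM-protected 4-bromoguaiacol, which is made from guaiacol.
3. **Step 13** (Ni coupling of a β-branched iodide with an electron-rich aryl bromide, where homocoupling or reduction competes).
   Fallback: a polar aryl-ketone route. Convert imide **14** to the Weinreb amide, add the aryllithium from **9**, then deoxygenate the ketone with Et3SiH/TFA. The α-stereocentre is at some risk of epimerisation in the ketone.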